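**Plan**
- Retrosynthesis: cut C3–C(=O) (side chain leaves as an acid chloride). Take O2 out of C1–O2–C3 (lactone back to cyclopentanone) and cut C4–CH3. Then cut C1–C3, C3–C4 and C4a–C7a (diquinane back to enyne + CO), and last C1–C3' (alkyne + iodocoumarin).
- Enabling feature: in the cyclopenta[c]pyran ring, O2 stands between C3 and C1. C1 is a secondary carbon whose coumarin-3-yl group (C3'=C4'–O) stabilises positive charge. With O2 deleted, C1, C3, C4, C4a and C7a form the ketone ring of a cis-bicyclo[3.3.0]octan-3-one with C3 as the carbonyl carbon.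
- Forward: coumarin ring, Sonogashira union with the citronellal-derived enyne, and both carbocycles at once by Pauson–Khand reaction. Then C4 methylation, enone saturation, one-oxygen ring expansion to the δ-lactone, C3=C4 via ketene acetal phosphate and stannane, acylation, and two deprotections.
- Stereochemistry: C7 comes from (S)-citronellal, C4a from C7 in the Pauson–Khand step, and C7a from convex-face hydrogenation. C1 comes from equilibration to the exo epimer and retention in the 1,2-shift. The carbinol centre comes from (R)-2-hydroxy-3-methylbutanoic acid, and C4 is transient.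

Key step: step 11

Remark: the labels C1, O2, C3, C4, C4a, C5, C6, C7, C7a of the target's cyclopenta[c]pyran are kept for the same atoms in all intermediates. Primed locants belong to the coumarin. Exo means the convex face, which carries the two ring-fusion hydrogens.

**Step 1**
Reactants: 1 2'-hydroxy-6'-methylacetophenone
Product: 2 4-hydroxy-5-methylcoumarin
Conditions: NaH (3 equiv), (EtO)2CO, toluene, 110 °C; 2 M HCl
Reagents that add atoms: diethyl carbonate, CCOC(=O)OCC
Why: Claisen-type C-acylation of the methyl ketone enolate by the carbonate, followed by lactonisation onto the phenol, is the standard entry to 4-hydroxycoumarins from 2'-hydroxyacetophenones.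

**Step 2**
Reactants: 2 4-hydroxy-5-methylcoumarin
Product: 3 4-methoxy-5-methylcoumarin
Conditions: Me2SO4 (1.2 equiv), K2CO3, acetone, 56 °C
Reagents that add atoms: dimethyl sulfate, COS(=O)(=O)OC
Why: Williamson-type O-alkylation of the ambident anion with a hard methylating agent should go mainly to O4', and any 2-methoxychromone isomer can be removed by chromatography.

**Step 3**
Reactants: 3 4-methoxy-5-methylcoumarin
Product: 4 3-iodo-4-methoxy-5-methylcoumarin
Conditions: NIS (1.1 equiv), TFA (0.2 equiv), MeCN, 50 °C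
Reagents that add atoms: N-iodosuccinimide, O=C1CCC(=O)N1I
Why: Electrophilic iodination takes place at C3', the nucleophilic β-carbon of the C3'=C4'–OMe enol ether, which is far more reactive than the benzo ring.

**Step 4**
Reactants: 5 (S)-citronellal
Product: 7 (3S)-3,7-dimethyloct-6-en-1-yne, via alkenyl nonaflate 6 (not isolated)
Conditions: n-C4F9SO2F (1.2 equiv), phosphazene base BTPP (2.5 equiv), DMF, −10 °C → rt
Reagents that add atoms: none
Why: One-pot enol nonaflation and E2 elimination (aldehyde-to-alkyne conversion without loss or gain of carbon) turns CH2–CHO into C≡CH, and the base is too weak to deprotonate the propargylic C–H of the stereocentre.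

**Step 5**
Reactants: 7 (3S)-3,7-dimethyloct-6-en-1-yne
Product: 9 (4S)-4-methylhex-5-ynal, via ozonide 8 (not isolated)
Conditions: O3, CH2Cl2, −78 °C (Sudan III end point); Me2S, −78 °C → rt
Reagents that add atoms: ozone, [O-][O+]=O
Why: Ozonolysis with reductive work-up is chemoselective because the electron-rich trisubstituted alkene reacts much faster than a terminal alkyne, and the indicator dye stops the ozone supply in time.

**Step 6**
Reactants: 9 (4S)-4-methylhex-5-ynal
Product: 10 (3S)-3-methylhept-6-en-1-yne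
Conditions: MePPh3Br, NaHMDS, THF, 0 °C; then 9, −78 °C → rt
Reagents that add atoms: methyltriphenylphosphonium bromide, C[P+](c1ccccc1)(c1ccccc1)c1ccccc1.[Br-]
Why: Wittig methylenation of the aldehyde is fast, the ylide is not basic enough to metalate the alkyne, and the stereocentre is γ to the carbonyl and cannot epimerise.

**Step 7**
Reactants: 10 (3S)-3-methylhept-6-en-1-yne; 4 3-iodo-4-methoxy-5-methylcoumarin
Product: 11 4-methoxy-5-methyl-3-[(3S)-3-methylhept-6-en-1-yn-1-yl]coumarin
Conditions: PdCl2(PPh3)2 (3 mol %), CuI (6 mol %), Et3N (3 equiv), THF, rt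
Reagents that add atoms: none
Why: Sonogashira coupling of 3-iodo-4-methoxy heterocycles of this type is known, and room temperature keeps the amine from demethylating O4' and starting a 5-endo-dig closure to a furocoumarin.

**Step 8**
Reactants: 11 4-methoxy-5-methyl-3-[(3S)-3-methylhept-6-en-1-yn-1-yl]coumarin
Product: 13 (4S,6aR)-3-(4-methoxy-5-methyl-2-oxo-2H-chromen-3-yl)-4-methyl-4,5,6,6a-tetrahydropentalen-2(1H)-one (C1=C7a enone; C7 methyl syn to C4a–H), via dicobalt hexacarbonyl complex 12 (not isolated)
Conditions: Co2(CO)8 (1.1 equiv), CH2Cl2, rt; NMO (8 equiv), 0 °C → rt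
Reagents that add atoms: dicobalt octacarbonyl (one CO becomes C3=O), [C-]#[O+].[C-]#[O+].[C-]#[O+].[C-]#[O+].[C-]#[O+].[C-]#[O+].[C-]#[O+].[C-]#[O+].[Co].[Co]
Why: In this intramolecular Pauson–Khand [2+2+1] reaction of a 1,6-enyne with a monosubstituted alkene the tether fixes the regiochemistry, and the propargylic C7 methyl takes the exo position of the forming cis-fused cobaltacycle to avoid the bulky coumarinyl group, which should place C4a–H syn to that methyl.

**Step 9**
Reactants: 13 C1=C7a enone
Product: 15 (1R,4S,6aR)-3-(4-methoxy-5-methyl-2-oxo-2H-chromen-3-yl)-1,4-dimethyl-4,5,6,6a-tetrahydropentalen-2(1H)-one (C4 methyl exo), via lithium dienolate 14 (not isolated)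
Conditions: LDA (1.05 equiv), THF, −78 °C; MeI (3 equiv), −78 → −30 °C
Reagents that add atoms: iodomethane, CI
Why: Kinetic α'-deprotonation occurs at C4, because C1 carries no hydrogen, and the enolate is alkylated from the convex face, syn to C4a–H, which sets the exo C4 methyl.

**Step 10**
Reactants: 15 C4-methylated enone
Product: 17 (1R,3R,3aR,4S,6aS)-3-(4-methoxy-5-methyl-2-oxo-2H-chromen-3-yl)-1,4-dimethylhexahydropentalen-2(1H)-one (cis-bicyclo[3.3.0]octan-3-one; coumarinyl group and both methyls exo), via endo-coumarinyl ketone 16 (not isolated)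
Conditions: H2 (10 bar), 10% Pd/C, EtOAc, rt; filter; DBU (0.2 equiv), rt
Reagents that add atoms: none
Why: Catalytic hydrogenation adds H2 syn to the convex face, the only mode that gives a cis-fused diquinane, so C7a–H is set syn to C4a–H with the coumarinyl group endo in 16, and DBU then epimerises the aryl-activated C1–H through the enolate to the less crowded exo epimer while the far less acidic, already exo C4 stays unchanged.

**Step 11**
Reactants: 17 exo-coumarinyl cis-bicyclo[3.3.0]octan-3-one
Product: 19 (1R,4R,4aS,7S,7aR)-1-(4-methoxy-5-methyl-2-oxo-2H-chromen-3-yl)-4,7-dimethylhexahydrocyclopenta[c]pyran-3(1H)-one, via Criegee adduct 18 (not isolated)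
Conditions: mCPBA (3 equiv), CH2Cl2, 0 °C → rt, dark
Reagents that add atoms: 3-chloroperoxybenzoic acid, O=C(OO)c1cccc(Cl)c1
Why: mCPBA adds to the C3 carbonyl to give Criegee adduct 18, which loses 3-chlorobenzoate while the C1–C3 bond lying antiperiplanar to O–O shifts to oxygen, so C1–O2 and O2–C3 form in one concerted 1,2-shift (Baeyer–Villiger oxidation; the closest precedent is the conversion of 2-arylcyclopentanones into 6-aryl δ-valerolactones). The six-membered lactone ring arises by one-atom ring expansion of the five-membered ketone ring, not by a cyclisation, and the cyclopentane ring is a spectator. No stereocentre is created, because C1 migrates with retention and carries the exo (1R) configuration fixed in step 10 into the lactone, while C4, C4a, C7 and C7a are untouched. The step needs migration of C1 rather than C4, both of which are secondary; the positive charge building up at C1 is delocalised through C3'=C4'–OMe as a vinylogous oxocarbenium ion, which the methyl-bearing C4 cannot match, and the rotamer of 18 with O–O anti to C1–C3 also keeps the aroyl peroxide arm away from the bulky coumarinyl group. The tetrasubstituted push–pull C3'=C4' bond is too hindered and too electron-poor to be epoxidised, and the weak acid formed catalyses the addition without ionising the C1–O bond of the product.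

**Step 12**
Reactants: 19 δ-lactone
Product: 21 (1R,4aS,7S,7aR)-1-(4-methoxy-5-methyl-2-oxo-2H-chromen-3-yl)-4,7-dimethyl-1,4a,5,6,7,7a-hexahydrocyclopenta[c]pyran-3-yl diphenyl phosphate, via potassium enolate 20 (not isolated)
Conditions: KHMDS (1.3 equiv), THF–DMPU, −78 °C; (PhO)2P(O)Cl (1.5 equiv); filtration through Et3N-treated silica
Reagents that add atoms: diphenyl chlorophosphate, O=P(Cl)(Oc1ccccc1)Oc1ccccc1
Why: Deprotonation of the only α-C–H of the lactone (C4–H) and O-phosphorylation of the enolate is the established route to lactone-derived ketene acetal phosphates, and it installs C3=C4 and removes the transient C4 stereocentre.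

**Step 13**
Reactants: 21 ketene acetal phosphate
Product: 22 4-methoxy-5-methyl-3-[(1R,4aS,7S,7aR)-4,7-dimethyl-3-(trimethylstannyl)-1,4a,5,6,7,7a-hexahydrocyclopenta[c]pyran-1-yl]coumarin
Conditions: Me3SnSnMe3 (1.5 equiv), Pd(PPh3)4 (8 mol %), LiCl (3 equiv), THF, 65 °C
Reagents that add atoms: hexamethylditin, C[Sn](C)(C)[Sn](C)(C)C
Why: Palladium-catalysed stannylation of a ketene acetal phosphate (oxidative addition into C3–O, Sn–Sn transmetalation, reductive elimination) is a known neutral route to cyclic α-alkoxyvinylstannanes, and LiCl in THF is too weak a nucleophile to attack the O-methyl group.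

**Step 14**
Reactants: 23 (R)-2-hydroxy-3-methylbutanoic acid
Product: 24 tert-butyldimethylsilyl (2R)-2-(tert-butyldimethylsilyloxy)-3-methylbutanoate
Conditions: TBSCl (2.4 equiv), imidazole (5 equiv), DMF, rt
Reagents that add atoms: tert-butyldimethylsilyl chloride, CC(C)(C)[Si](C)(C)Cl
Why: Imidazole-promoted silylation of both the hydroxyl and the carboxyl group does not touch the C–H of the stereocentre.

**Step 15**
Reactants: 24 bis-silylated hydroxy acid
Product: 25 (2R)-2-(tert-butyldimethylsilyloxy)-3-methylbutanoyl chloride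
Conditions: (COCl)2 (1.2 equiv), DMF (cat.), CH2Cl2, 0 °C → rt
Reagents that add atoms: oxalyl chloride, O=C(Cl)C(=O)Cl
Why: Vilsmeier-type conversion of a silyl ester into the acid chloride runs without base or free HCl, so the silyl ether survives and no ketene forms that could racemise the α-carbon.

**Step 16**
Reactants: 22 vinylstannane; 25 (2R)-2-(tert-butyldimethylsilyloxy)-3-methylbutanoyl chloride
Product: 26 3-{(1R,4aS,7S,7aR)-3-[(2R)-2-(tert-butyldimethylsilyloxy)-3-methylbutanoyl]-4,7-dimethyl-1,4a,5,6,7,7a-hexahydrocyclopenta[c]pyran-1-yl}-4-methoxy-5-methylcoumarin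
Conditions: Pd2(dba)3 (5 mol %), P(2-furyl)3 (20 mol %), THF, 50 °C
Reagents that add atoms: none
Why: Stille acylation of an α-alkoxyvinylstannane with an acid chloride forms C3–C(=O) under neutral conditions, so the carbinol stereocentre brought in from 23 is not enolised.

**Step 17**
Reactants: 26 fully protected ketone
Product: 28 3-{(1R,4aS,7S,7aR)-3-[(2R)-2-(tert-butyldimethylsilyloxy)-3-methylbutanoyl]-4,7-dimethyl-1,4a,5,6,7,7a-hexahydrocyclopenta[c]pyran-1-yl}-4-hydroxy-5-methylcoumarin, via lithium coumarinolate 27 (not isolated)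
Conditions: LiCl (10 equiv), DMSO, 55 °C; 0.5 M HCl, 0 °C
Reagents that add atoms: none
Why: In this Krapcho-type SN2 demethylation of a vinylogous methyl carbonate, known for methyl tetronates, chloride attacks the O-methyl group, which C5'–CH3 and C1 twist out of conjugation, the stabilised 4-oxide leaves, and no base able to enolise the ketone is present.

**Step 18**
Reactants: 28 silyl ether of the target
Product: 29 target, 3-{(1R,4aS,7S,7aR)-3-[(2R)-2-hydroxy-3-methylbutanoyl]-4,7-dimethyl-1,4a,5,6,7,7a-hexahydrocyclopenta[c]pyran-1-yl}-4-hydroxy-5-methylcoumarin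
Conditions: HF·pyridine, pyridine, THF, 0 °C → rt
Reagents that add atoms: none
Why: Fluoride-mediated cleavage of the TBS ether in a buffered, weakly acidic medium avoids the basic conditions under which an α-hydroxy ketone could epimerise or undergo an α-ketol shift.

**Compound list**
1 | 2'-hydroxy-6'-methylacetophenone | CC(=O)c1c(C)cccc1O | starting material
2 | 4-hydroxy-5-methylcoumarin | Cc1cccc2oc(=O)cc(O)c12 | intermediate
3 | 4-methoxy-5-methylcoumarin | COc1cc(=O)oc2cccc(C)c12 | intermediate
4 | 3-iodo-4-methoxy-5-methylcoumarin | COc1c(I)c(=O)oc2cccc(C)c12 | intermediate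
5 | (S)-citronellal, (3S)-3,7-dimethyloct-6-enal | C[C@@H](CCC=C(C)C)CC=O | starting material
6 | (3S)-3,7-dimethylocta-1,6-dien-1-yl nonafluorobutane-1-sulfonate (E/Z mixture) | C[C@@H](CCC=C(C)C)C=COS(=O)(=O)C(F)(F)C(F)(F)C(F)(F)C(F)(F)F | intermediate
7 | (3S)-3,7-dimethyloct-6-en-1-yne | C[C@@H](CCC=C(C)C)C#C | intermediate
8 | 3,3-dimethyl-5-[(3S)-3-methylpent-4-yn-1-yl]-1,2,4-trioxolane (ozonide) | C[C@@H](CCC1OOC(C)(C)O1)C#C | intermediate
9 | (4S)-4-methylhex-5-ynal | C[C@@H](CCC=O)C#C | intermediate
10 | (3S)-3-methylhept-6-en-1-yne | C[C@@H](CCC=C)C#C | intermediate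
11 | 4-methoxy-5-methyl-3-[(3S)-3-methylhept-6-en-1-yn-1-yl]coumarin | C[C@@H](CCC=C)C#Cc1c(OC)c2c(C)cccc2oc1=O | intermediate
12 | hexacarbonyldicobalt complex of the alkyne of 11 (dicobaltatetrahedrane) | C[C@@H](CCC=C)C12C3(c4c(OC)c5c(C)cccc5oc4=O)[Co]1(=C=O)(=C=O)(=C=O)[Co]23(=C=O)(=C=O)=C=O | intermediate
13 | (4S,6aR)-3-(4-methoxy-5-methyl-2-oxo-2H-chromen-3-yl)-4-methyl-4,5,6,6a-tetrahydropentalen-2(1H)-one | C1C(=O)C(c2c(OC)c3c(C)cccc3oc2=O)=C2[C@@H]1CC[C@@H]2C | intermediate
14 | lithium cross-conjugated dienolate of 13 (C3=C4 enolate) | C1=C([O-])C(c2c(OC)c3c(C)cccc3oc2=O)=C2[C@@H]1CC[C@@H]2C.[Li+] | intermediate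
15 | (1R,4S,6aR)-3-(4-methoxy-5-methyl-2-oxo-2H-chromen-3-yl)-1,4-dimethyl-4,5,6,6a-tetrahydropentalen-2(1H)-one | C[C@H]1C(=O)C(c2c(OC)c3c(C)cccc3oc2=O)=C2[C@@H]1CC[C@@H]2C | intermediate
16 | (1R,3S,3aR,4S,6aS)-3-(4-methoxy-5-methyl-2-oxo-2H-chromen-3-yl)-1,4-dimethylhexahydropentalen-2(1H)-one (coumarinyl endo) | C[C@H]1C(=O)[C@H](c2c(OC)c3c(C)cccc3oc2=O)[C@H]2[C@@H]1CC[C@@H]2C | intermediate
17 | (1R,3R,3aR,4S,6aS)-3-(4-methoxy-5-methyl-2-oxo-2H-chromen-3-yl)-1,4-dimethylhexahydropentalen-2(1H)-one (coumarinyl exo; key-step precursor) | C[C@H]1C(=O)[C@@H](c2c(OC)c3c(C)cccc3oc2=O)[C@H]2[C@@H]1CC[C@@H]2C | intermediate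
18 | Criegee adduct of 17 with mCPBA (C3 carries OH and OOC(O)Ar; configuration at C3 not specified) | C[C@H]1C(O)(OOC(=O)c2cccc(Cl)c2)[C@@H](c2c(OC)c3c(C)cccc3oc2=O)[C@H]2[C@@H]1CC[C@@H]2C | intermediate
19 | (1R,4R,4aS,7S,7aR)-1-(4-methoxy-5-methyl-2-oxo-2H-chromen-3-yl)-4,7-dimethylhexahydrocyclopenta[c]pyran-3(1H)-one (key-step product) | C[C@H]1C(=O)O[C@@H](c2c(OC)c3c(C)cccc3oc2=O)[C@H]2[C@@H]1CC[C@@H]2C | intermediate
20 | potassium enolate of 19 | CC1=C([O-])O[C@@H](c2c(OC)c3c(C)cccc3oc2=O)[C@H]2[C@@H]1CC[C@@H]2C.[K+] | intermediate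
21 | C3 diphenyl phosphate of the C3=C4 ketene acetal (1R,4aS,7S,7aR) | CC1=C(OP(=O)(Oc2ccccc2)Oc2ccccc2)O[C@@H](c2c(OC)c3c(C)cccc3oc2=O)[C@H]2[C@@H]1CC[C@@H]2C | intermediate
22 | C3 trimethylstannane (1R,4aS,7S,7aR) | CC1=C([Sn](C)(C)C)O[C@@H](c2c(OC)c3c(C)cccc3oc2=O)[C@H]2[C@@H]1CC[C@@H]2C | intermediate
23 | (R)-2-hydroxy-3-methylbutanoic acid | CC(C)[C@@H](O)C(=O)O | starting material
24 | tert-butyldimethylsilyl (2R)-2-(tert-butyldimethylsilyloxy)-3-methylbutanoate | CC(C)[C@@H](O[Si](C)(C)C(C)(C)C)C(=O)O[Si](C)(C)C(C)(C)C | intermediate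
25 | (2R)-2-(tert-butyldimethylsilyloxy)-3-methylbutanoyl chloride | CC(C)[C@@H](O[Si](C)(C)C(C)(C)C)C(=O)Cl | intermediate
26 | O4'-methyl, O-TBS protected target | CC1=C(C(=O)[C@H](O[Si](C)(C)C(C)(C)C)C(C)C)O[C@@H](c2c(OC)c3c(C)cccc3oc2=O)[C@H]2[C@@H]1CC[C@@H]2C | intermediate
27 | lithium 4'-coumarinolate of 28 | CC1=C(C(=O)[C@H](O[Si](C)(C)C(C)(C)C)C(C)C)O[C@@H](c2c([O-])c3c(C)cccc3oc2=O)[C@H]2[C@@H]1CC[C@@H]2C.[Li+] | intermediate
28 | O-TBS protected target | CC1=C(C(=O)[C@H](O[Si](C)(C)C(C)(C)C)C(C)C)O[C@@H](c2c(O)c3c(C)cccc3oc2=O)[C@H]2[C@@H]1CC[C@@H]2C | intermediate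
29 | CNP0214255.1, 3-{(1R,4aS,7S,7aR)-3-[(2R)-2-hydroxy-3-methylbutanoyl]-4,7-dimethyl-1,4a,5,6,7,7a-hexahydrocyclopenta[c]pyran-1-yl}-4-hydroxy-5-methylcoumarin | CC1=C(C(=O)[C@H](O)C(C)C)O[C@@H](c2c(O)c3c(C)cccc3oc2=O)[C@H]2[C@@H]1CC[C@@H]2C | target

**Step count**
- Total step count: 18.
- Longest linear sequence: 13 steps. From 5 these are steps 4–13 and 16–18. The line from 1 is equally long (steps 1–3, 7–13, 16–18).

**Steps most likely to fail**

**Step 11 (Baeyer–Villiger oxidation).**
- What may go wrong: the C3 carbonyl is flanked by two branched carbons, so addition of the peracid may be slow. Migration of C4 may then compete with that of C1, or the C1 enol may be oxidised.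
- Fallback: it sets out from 17 and returns at 19, and it cuts the C1–C3 bond oxidatively instead of inserting oxygen.
- Soft enolisation (TMSOTf, Et3N, CH2Cl2, 0 °C) should give the conjugated C1=C3 trimethylsilyl enol ether F1.
- Ozonolysis (O3, CH2Cl2, −78 °C; Me2S; aqueous work-up) opens the ring to the coumarinyl ketone carboxylic acid F2.
- Luche reduction (NaBH4, CeCl3, MeOH, −40 °C) gives the hydroxy acid F3 as a mixture of C1 epimers.
- Camphorsulfonic acid in CH2Cl2 then closes the lactone. The C1–O bond ionises reversibly, so both epimers can drain into the more stable exo lactone 19.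

**Step 16 (Stille acylation).**
- What may go wrong: transmetalation of the tetrasubstituted α-alkoxyvinylstannane may be slow. Protodestannylation, decarbonylation of the acylpalladium species or racemisation of the acid chloride through its ketene may then take over.
- Fallback: it sets out from 22 and 25 and returns at 26, and it forms the C3–C bond by carbonyl addition at the alcohol oxidation level.
- Tin–iodine exchange (I2, CH2Cl2, −78 °C) converts 22 into the C3 iodo enol ether F4.
- Reduction of 25 with LiAlH(Ot-Bu)3 (THF, −78 °C) gives (2R)-2-(tert-butyldimethylsilyloxy)-3-methylbutanal F5.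
- Nozaki–Hiyama–Kishi coupling (CrCl2, cat. NiCl2, DMF, rt), which tolerates the coumarin, joins the two to the allylic alcohol F6. Its new carbinol centre is of no consequence.
- Dess–Martin oxidation (NaHCO3, CH2Cl2) then gives 26.

**Step 10 (hydrogenation of the tetrasubstituted enone).**
- What may go wrong: the twisted coumarinyl group with its two flanking substituents and the exo C7 methyl may keep C1=C7a off the catalyst surface. Conversion may then stall, or the coumarin may be reduced under forcing pressure.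
- Fallback: it sets out from 15 and returns at 17, and it replaces surface hydrogenation by homogeneous 1,4-hydride transfer with trapping on oxygen.
- Rhodium-catalysed conjugate hydrosilylation (Et3SiH, RhCl(PPh3)3, toluene, 60 °C) should deliver hydride to C7a from the convex face. This gives the C1=C3 triethylsilyl enol ether F7.
- TBAF/AcOH (THF, 0 °C) protonates F7, and DBU equilibrates the product to the exo ketone 17.

**Further compounds**
F1 | step 11 | C1=C3 trimethylsilyl enol ether of 17 | C[C@H]1C(O[Si](C)(C)C)=C(c2c(OC)c3c(C)cccc3oc2=O)[C@H]2[C@@H]1CC[C@@H]2C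
F2 | step 11 | keto acid from C1–C3 cleavage (C1 = coumarinyl ketone, C3 = CO2H; C4, C4a, C7, C7a as in 17) | C[C@@H](C(=O)O)[C@H]1CC[C@H](C)[C@H]1C(=O)c1c(OC)c2c(C)cccc2oc1=O
F3 | step 11 | hydroxy acid (C1 carbinol, epimer mixture) | C[C@@H](C(=O)O)[C@H]1CC[C@H](C)[C@H]1C(O)c1c(OC)c2c(C)cccc2oc1=O
F4 | step 16 | C3 iodo enol ether (1R,4aS,7S,7aR) | CC1=C(I)O[C@@H](c2c(OC)c3c(C)cccc3oc2=O)[C@H]2[C@@H]1CC[C@@H]2C
F5 | step 16 | (2R)-2-(tert-butyldimethylsilyloxy)-3-methylbutanal | CC(C)[C@@H](O[Si](C)(C)C(C)(C)C)C=O
F6 | step 16 | allylic alcohol at the side-chain carbonyl carbon (epimer mixture) | CC1=C(C(O)[C@H](O[Si](C)(C)C(C)(C)C)C(C)C)O[C@@H](c2c(OC)c3c(C)cccc3oc2=O)[C@H]2[C@@H]1CC[C@@H]2C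
F7 | step 10 | C1=C3 triethylsilyl enol ether from conjugate hydrosilylation of 15 | C[C@H]1C(O[Si](CC)(CC)CC)=C(c2c(OC)c3c(C)cccc3oc2=O)[C@H]2[C@@H]1CC[C@@H]2C
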